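The data were computed from invented constants.

the same everywhere: free catalyst 4.5 mM; second catalyst 0.92 mM

| run | substrate | partner | remark |
|---|---|---|---|
| Monday's | 0.092 M | 0.083 M | run made earlier |
| Saturday's | 0.092 M | 0.12 M | run made earlier |
| Wednesday's | 0.14 M | 0.166 M | run made earlier |
| flask | 0.092 M | 0.166 M |  |

| run | time / min | target / % |
|---|---|---|
| Monday's | 3.00 | 19.8 |
| Monday's | 6.00 | 32.9 |
| Monday's | 15.0 | 46.8 |
| Monday's | 40.0 | 49.9 |
| Saturday's | 3.00 | 20.9 |
| Saturday's | 6.00 | 33.1 |
| Saturday's | 15.0 | 46.5 |
| Saturday's | 40.0 | 50.1 |
| Wednesday's | 5.00 | 30.3 |
| Wednesday's | 12.0 | 43.9 |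
| Wednesday's | 25.0 | 49.6 |
| Wednesday's | 40.0 | 49.7 |

(readings scatter by 0.3 percentage points)

- apparent order in partner when 50 % of the substrate are converted (percent change of the rate of making target for one percent more partner charged)

- "the catalyst" is free catalyst with its forms; second catalyst is a second catalyst
- what has left substrate counts as converted, also if it is not yet product

- At early times partner shows itself: at 3.00 min Saturday's target stands 1.1 percentage points above Monday's, yet at 40.0 min the two read 50.1 % and 49.9 %.
- A reading: target trails the loss of substrate by a lag τ = c/B, where B is the partner present and c a constant. The lag is the life of an unseen intermediate, taken up in pseudo-first-order fashion by partner.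
- The loss of substrate, the feed f, shows no partner in its plateaus, so a first guess for the order is zero.
- The objection is that f is falling at some rate λ, and a trailing target runs ahead of a falling feed: r = f/(1 − ε), with ε = λτ.
- For λ, take y as the target fraction and u = −ln(1 − y). The distance of u from ln 2 shrinks as exp(−λt), and the middle readings of the 3 runs give λ = 0.162 min⁻¹.
- For c, the gap between two runs equals the slope of the curve times their difference in lag. One pair is thin, though: at 6.00 min the gap is 0.2 points. So both pairs are pooled, giving a summed gap of 1.3 points from 4 readings, with a scatter of 0.6 points.
- At half conversion the flask holds B = 0.120 M, so τ = 0.184 min, much shorter than 6.17 min, the feed's decay time.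
- That gives ε = 0.0299, the lag share: lag time over feed decay time, a small correction to f.
- One percent more partner charged raises B by B₀/B percent, with B₀ the charge, so my order is −ε/(1 − ε)·B₀/B = −0.0426. The scatter of the gap is 46.2 % of the gap itself, so this is a sign and a rough size.
- The forecast gives 0, holding that “Partner must enter after the rate-limiting step”.
- The flask gives −0.066 at 0.529 h; by 0.500 h its free catalyst stands at 0.874 % of the catalyst charged.

    substrate + free catalyst → free catalyst + intermediate (k = 24.5 M⁻¹ min⁻¹)
    partner + second catalyst + intermediate → second catalyst + target (k = 31400 M⁻² min⁻¹)
    free catalyst → spent catalyst (k = 0.158 min⁻¹)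

- Read back through the same relation, this value asks a lag share of 0.0457 in the flask, larger than my 0.0299. Monday's run holds 0.0370 M of partner at the same conversion, so its lag share scales to 0.148 and its order to −0.390.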